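**Strategy.** The cyclopentene (C1 bearing CH2OAc, C2 bearing CHO, C3 bearing the side chain, C4 and C5 methylene) is closed last between alkene carbon C1 and methylene C5. The key step exploits the C1=C2–CHO enal: C1, its β-carbon, is carried as the enol triflate carbon of a 3-substituted tetronic acid, whose lactone also locks the cis CH2O/C=O pair, while C5 is the terminus of a vinyl group on stereogenic C3. Hydroboration with 9-BBN and intramolecular B-alkyl Suzuki–Miyaura coupling forge C1–C5 in one operation, giving a cyclopentene-fused butenolide. Both stereocentres arise from one amine-catalysed syn-selective aldehyde–nitroalkene Michael addition.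

Key step: step 9

Remark on the chemistry: the amine-catalysed Michael addition is taken to follow its usual syn topicity, so the (R)-configured diarylprolinol silyl ether is chosen to give the (3S,4S) adduct; compounds 1, 2, 5, 8, 13 and 17 are taken as commercial.

Step 1
Reactants: 1 geranyl bromide, (2E)-1-bromo-3,7-dimethylocta-2,6-diene; 2 acetonitrile
Product: 3 (4E)-5,9-dimethyldeca-4,8-dienenitrile
Conditions: LiN(i-Pr)2, MeCN (3 equiv), THF, −78 °C; then 1, −78 → −20 °C
Reagents that add atoms: none
Why: SN2 alkylation of lithiated acetonitrile by the primary allylic bromide should extend the chain by two carbons, the excess anion suppressing dialkylation and the E-alkene staying untouched.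

Step 2
Reactants: 3 (4E)-5,9-dimethyldeca-4,8-dienenitrile
Product: 4 (4E)-5,9-dimethyldeca-4,8-dienal
Conditions: i-Bu2AlH (1.2 equiv), CH2Cl2, −78 °C; then 1 M aq. HCl, 0 °C
Reagents that add atoms: water, O
Why: Partial reduction of the nitrile with i-Bu2AlH stops at the N-aluminio imine, which hydrolyses to the aldehyde on work-up.

Step 3
Reactants: 4 (4E)-5,9-dimethyldeca-4,8-dienal; 5 nitromethane
Product: 7 (1E,5E)-6,10-dimethyl-1-nitroundeca-1,5,9-triene, via nitro alcohol 6 (not isolated)
Conditions: MeNO2 (3 equiv), KOt-Bu (5 mol%), THF/t-BuOH, 0 °C; volatiles removed; then MsCl (1.3 equiv), Et3N (2.6 equiv), CH2Cl2, −10 °C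
Reagents that add atoms: none
Why: A Henry addition followed by mesylation and E1cB elimination should give the conjugated nitroalkene as the thermodynamically preferred E isomer.

Step 4
Reactants: 7 (1E,5E)-6,10-dimethyl-1-nitroundeca-1,5,9-triene; 8 methyl 4-oxobutanoate
Product: 9 methyl (3S,4S,7E)-3-formyl-8,12-dimethyl-4-(nitromethyl)trideca-7,11-dienoate
Conditions: (R)-α,α-diphenylprolinol trimethylsilyl ether (10 mol%), 4-nitrophenol (20 mol%), 8 (2 equiv), toluene, rt
Reagents that add atoms: none
Why: In this enamine-catalysed Michael addition the E-enamine of 8, shielded on one face by the diaryl(silyloxy)methyl group, should add to the nitroalkene through the synclinal open transition state, which sets C3 and the adjacent side-chain centre together as the syn pair, the (R)-catalyst giving the (3S,4S) adduct.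

Step 5
Reactants: 9 methyl (3S,4S,7E)-3-formyl-8,12-dimethyl-4-(nitromethyl)trideca-7,11-dienoate (used crude)
Product: 10 methyl (3R,4S,7E)-3-ethenyl-8,12-dimethyl-4-(nitromethyl)trideca-7,11-dienoate
Conditions: Ph3PCH3Br (3 equiv), KN(SiMe3)2 (2.8 equiv), THF, −78 °C; 9 added, −78 → 0 °C; aq. NH4Cl
Reagents that add atoms: methyltriphenylphosphonium bromide, C[P+](c1ccccc1)(c1ccccc1)c1ccccc1.[Br-]
Why: Wittig methylenation with an excess of the unstabilised ylide should convert the aldehyde to the vinyl group faster than C3 epimerises, the acidic nitromethyl group being masked as its nitronate and reprotonated on work-up.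

Step 6
Reactants: 10 methyl (3R,4S,7E)-3-ethenyl-8,12-dimethyl-4-(nitromethyl)trideca-7,11-dienoate
Product: 12 methyl (3R,4S,7E)-4-(dimethoxymethyl)-3-ethenyl-8,12-dimethyltrideca-7,11-dienoate, via sodium nitronate 11 (not isolated)
Conditions: NaOMe (1.1 equiv), MeOH, 0 °C; then added to conc. H2SO4/MeOH (1:5), −40 °C, 15 min; cold aq. NaHCO3
Reagents that add atoms: methanol, CO
Why: A Nef reaction run in acidic methanol should solvolyse the nitronate directly to the dimethyl acetal, so no free aldehyde next to the side-chain stereocentre is exposed and the cold, brief acid contact spares the trisubstituted alkenes.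

Step 7
Reactants: 12 methyl (3R,4S,7E)-4-(dimethoxymethyl)-3-ethenyl-8,12-dimethyltrideca-7,11-dienoate; 13 acetoxyacetyl chloride
Product: 15 3-[(3R,4S,7E)-4-(dimethoxymethyl)-8,12-dimethyltrideca-1,7,11-trien-3-yl]-4-hydroxyfuran-2(5H)-one, via acetoxy keto ester 14 (not isolated)
Conditions: LiN(SiMe3)2 (2.2 equiv), THF, −78 °C; 13 (1.1 equiv); then MeOH, K2CO3 (2 equiv), 0 °C → rt; aq. NaH2PO4 to pH 4
Reagents that add atoms: none
Why: Crossed Claisen C-acylation of the ester enolate, methanolysis of the acetate and 5-exo-trig lactonisation of the resulting γ-hydroxy β-keto ester should give the tetronic acid, driven by formation of the stabilised tetronate anion, the configuration at the acylated carbon being irrelevant because it becomes sp2.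

Step 8
Reactants: 15 3-[(3R,4S,7E)-4-(dimethoxymethyl)-8,12-dimethyltrideca-1,7,11-trien-3-yl]-4-hydroxyfuran-2(5H)-one
Product: 16 4-[(3R,4S,7E)-4-(dimethoxymethyl)-8,12-dimethyltrideca-1,7,11-trien-3-yl]-5-oxo-2,5-dihydrofuran-3-yl trifluoromethanesulfonate
Conditions: Tf2O (1.1 equiv), i-Pr2NEt (1.5 equiv), CH2Cl2, −78 °C
Reagents that add atoms: trifluoromethanesulfonic anhydride, FC(F)(F)S(=O)(=O)OS(=O)(=O)C(F)(F)F
Why: O-Sulfonylation of the vinylogous acid under amine base should give the enol triflate at the future C1 without touching the acetal.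

Step 9
Reactants: 16 4-[(3R,4S,7E)-4-(dimethoxymethyl)-8,12-dimethyltrideca-1,7,11-trien-3-yl]-5-oxo-2,5-dihydrofuran-3-yl trifluoromethanesulfonate; 17 9-borabicyclo[3.3.1]nonane (9-BBN)
Product: 19 (6R)-6-[(2S,5E)-1,1-dimethoxy-6,10-dimethylundeca-5,9-dien-2-yl]-3,4,5,6-tetrahydro-1H-cyclopenta[c]furan-1-one, via alkylborane 18 (not isolated)
Conditions: 9-BBN (1.3 equiv), THF, 0 °C → rt; then PdCl2(dppf) (10 mol%), AsPh3 (10 mol%), K3PO4 (3 equiv), H2O (10 equiv), THF/DMF, 0.005 M, 50 °C, degassed
Reagents that add atoms: none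
Why: 9-BBN should add across the only monosubstituted alkene with boron at terminal C5 to give alkylborane 18, after which zerovalent palladium inserts into the C1–OTf bond at the β-carbon of the unsaturated lactone, phosphate-assisted transmetalation moves the primary alkyl group from boron to the alkenylpalladium triflate (divalent palladium) and reductive elimination forms C1–C5. The closest known reaction type is the tandem hydroboration/intramolecular B-alkyl Suzuki–Miyaura coupling of alkenyl halides and enol triflates that carry a remote terminal alkene, which is established for five- and six-membered carbocycles. The cyclopentene is closed by C(sp2)–C(sp3) reductive elimination from a six-membered alkyl(alkenyl)palladacycle, so the C1=C2 double bond ends inside the new ring. No stereocentre is created, and C3 and the side-chain centre carry no acidifying group under phosphate base and should be retained. The step needs chemoselective hydroboration, secured by the strong preference of 9-BBN for the terminal vinyl group over the two trisubstituted alkenes and the electron-poor enol triflate alkene, and cyclisation in preference to oligomerisation or triflate hydrolysis, secured by high dilution, the five-membered ring size and a non-hydroxide base. The lactone ring holds the triflate-bearing carbon and C3 on the same side of the alkene, so no alkene geometry has to be controlled.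

Step 10
Reactants: 19 (6R)-6-[(2S,5E)-1,1-dimethoxy-6,10-dimethylundeca-5,9-dien-2-yl]-3,4,5,6-tetrahydro-1H-cyclopenta[c]furan-1-one
Product: 21 [(3R)-3-[(2S,5E)-1,1-dimethoxy-6,10-dimethylundeca-5,9-dien-2-yl]-2-[methoxy(methyl)carbamoyl]cyclopent-1-en-1-yl]methyl acetate, via hydroxy amide 20 (not isolated)
Conditions: MeNH(OMe)·HCl (4 equiv), AlMe3 (4 equiv), CH2Cl2, 0 °C → rt; then pyridine, Ac2O, DMAP (cat.), 0 °C, same flask
Reagents that add atoms: N,O-dimethylhydroxylamine hydrochloride, CNOC.Cl; acetic anhydride, CC(=O)OC(C)=O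
Why: Aminolysis of the lactone with the aluminium amide should open the butenolide to the Z-hydroxy N-methoxy-N-methylamide, whose primary allylic alkoxide is acetylated in the same flask before it can relactonise, which differentiates the two oxygenated carbons on C1 and C2 unambiguously.

Step 11
Reactants: 21 [(3R)-3-[(2S,5E)-1,1-dimethoxy-6,10-dimethylundeca-5,9-dien-2-yl]-2-[methoxy(methyl)carbamoyl]cyclopent-1-en-1-yl]methyl acetate
Product: 22 [(3R)-3-[(2S,5E)-1,1-dimethoxy-6,10-dimethylundeca-5,9-dien-2-yl]-2-formylcyclopent-1-en-1-yl]methyl acetate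
Conditions: Cp2Zr(H)Cl (1.5 equiv), THF, rt, 20 min; then wet SiO2
Reagents that add atoms: none
Why: Hydrozirconation of the amide carbonyl gives a stable zirconium hemiaminal that releases the aldehyde only on work-up, a chemoselective amide-to-aldehyde reduction that should leave the acetate, the acetal and the trisubstituted alkenes untouched.

Step 12
Reactants: 22 [(3R)-3-[(2S,5E)-1,1-dimethoxy-6,10-dimethylundeca-5,9-dien-2-yl]-2-formylcyclopent-1-en-1-yl]methyl acetate
Product: 23 [(3R)-3-[(2S,5E)-6,10-dimethyl-1-oxoundeca-5,9-dien-2-yl]-2-formylcyclopent-1-en-1-yl]methyl acetate (target)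
Conditions: AcOH/THF/H2O (3:1:1), 40 °C
Reagents that add atoms: water, O
Why: Mild acid-catalysed acetal hydrolysis should release the α-branched aldehyde last, under conditions too weak to cleave the allylic acetate, isomerise the polyene or epimerise the new α-stereocentre.

Compound list
1 | geranyl bromide, (2E)-1-bromo-3,7-dimethylocta-2,6-diene | BrC/C=C(\C)CCC=C(C)C | starting material
2 | acetonitrile | CC#N | starting material
3 | (4E)-5,9-dimethyldeca-4,8-dienenitrile | N#CCC/C=C(\C)CCC=C(C)C | intermediate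
4 | (4E)-5,9-dimethyldeca-4,8-dienal | O=CCC/C=C(\C)CCC=C(C)C | intermediate
5 | nitromethane | C[N+](=O)[O-] | starting material
6 | (5E)-6,10-dimethyl-1-nitroundeca-5,9-dien-2-ol (racemic nitro alcohol) | [O-][N+](=O)CC(O)CC/C=C(\C)CCC=C(C)C | intermediate
7 | (1E,5E)-6,10-dimethyl-1-nitroundeca-1,5,9-triene | [O-][N+](=O)/C=C/CC/C=C(\C)CCC=C(C)C | intermediate
8 | methyl 4-oxobutanoate | COC(=O)CCC=O | starting material
9 | methyl (3S,4S,7E)-3-formyl-8,12-dimethyl-4-(nitromethyl)trideca-7,11-dienoate | COC(=O)C[C@@H]([C@@H](C[N+](=O)[O-])CC/C=C(\C)CCC=C(C)C)C=O | intermediate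
10 | methyl (3R,4S,7E)-3-ethenyl-8,12-dimethyl-4-(nitromethyl)trideca-7,11-dienoate | COC(=O)C[C@@H]([C@@H](C[N+](=O)[O-])CC/C=C(\C)CCC=C(C)C)C=C | intermediate
11 | sodium nitronate of 10 | COC(=O)C[C@@H]([C@@H](C=[N+]([O-])[O-])CC/C=C(\C)CCC=C(C)C)C=C.[Na+] | intermediate
12 | methyl (3R,4S,7E)-4-(dimethoxymethyl)-3-ethenyl-8,12-dimethyltrideca-7,11-dienoate | COC(=O)C[C@@H]([C@@H](C(OC)OC)CC/C=C(\C)CCC=C(C)C)C=C | intermediate
13 | acetoxyacetyl chloride | CC(=O)OCC(Cl)=O | starting material
14 | methyl (3R,4S,7E)-2-(acetoxyacetyl)-4-(dimethoxymethyl)-3-ethenyl-8,12-dimethyltrideca-7,11-dienoate (mixture at C2) | COC(=O)C(C(=O)COC(C)=O)[C@@H]([C@@H](C(OC)OC)CC/C=C(\C)CCC=C(C)C)C=C | intermediate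
15 | 3-[(3R,4S,7E)-4-(dimethoxymethyl)-8,12-dimethyltrideca-1,7,11-trien-3-yl]-4-hydroxyfuran-2(5H)-one | O=C1OCC(O)=C1[C@@H]([C@@H](C(OC)OC)CC/C=C(\C)CCC=C(C)C)C=C | intermediate
16 | 4-[(3R,4S,7E)-4-(dimethoxymethyl)-8,12-dimethyltrideca-1,7,11-trien-3-yl]-5-oxo-2,5-dihydrofuran-3-yl trifluoromethanesulfonate | O=C1OCC(OS(=O)(=O)C(F)(F)F)=C1[C@@H]([C@@H](C(OC)OC)CC/C=C(\C)CCC=C(C)C)C=C | intermediate
17 | 9-borabicyclo[3.3.1]nonane (9-BBN) | B1C2CCCC1CCC2 | starting material
18 | 4-[(3R,4S,7E)-1-(9-borabicyclo[3.3.1]nonan-9-yl)-4-(dimethoxymethyl)-8,12-dimethyltrideca-7,11-dien-3-yl]-5-oxo-2,5-dihydrofuran-3-yl trifluoromethanesulfonate | O=C1OCC(OS(=O)(=O)C(F)(F)F)=C1[C@@H]([C@@H](C(OC)OC)CC/C=C(\C)CCC=C(C)C)CCB2C3CCCC2CCC3 | intermediate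
19 | (6R)-6-[(2S,5E)-1,1-dimethoxy-6,10-dimethylundeca-5,9-dien-2-yl]-3,4,5,6-tetrahydro-1H-cyclopenta[c]furan-1-one | O=C1OCC2=C1[C@@H]([C@@H](C(OC)OC)CC/C=C(\C)CCC=C(C)C)CC2 | intermediate
20 | (5R)-5-[(2S,5E)-1,1-dimethoxy-6,10-dimethylundeca-5,9-dien-2-yl]-2-(hydroxymethyl)-N-methoxy-N-methylcyclopent-1-ene-1-carboxamide | OCC1=C(C(=O)N(C)OC)[C@@H]([C@@H](C(OC)OC)CC/C=C(\C)CCC=C(C)C)CC1 | intermediate
21 | [(3R)-3-[(2S,5E)-1,1-dimethoxy-6,10-dimethylundeca-5,9-dien-2-yl]-2-[methoxy(methyl)carbamoyl]cyclopent-1-en-1-yl]methyl acetate | CC(=O)OCC1=C(C(=O)N(C)OC)[C@@H]([C@@H](C(OC)OC)CC/C=C(\C)CCC=C(C)C)CC1 | intermediate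
22 | [(3R)-3-[(2S,5E)-1,1-dimethoxy-6,10-dimethylundeca-5,9-dien-2-yl]-2-formylcyclopent-1-en-1-yl]methyl acetate | CC(=O)OCC1=C(C=O)[C@@H]([C@@H](C(OC)OC)CC/C=C(\C)CCC=C(C)C)CC1 | intermediate
23 | [(3R)-3-[(2S,5E)-6,10-dimethyl-1-oxoundeca-5,9-dien-2-yl]-2-formylcyclopent-1-en-1-yl]methyl acetate | CC(=O)OCC1=C(C=O)[C@@H]([C@@H](C=O)CC/C=C(\C)CCC=C(C)C)CC1 | target

Total step count: 12. Longest linear sequence: 12 steps (1 to 23).

Steps most likely to fail

Step 9 (key step). The enol triflate may be hydrolysed by the aqueous base before oxidative addition, the alkylpalladium may undergo β-hydride elimination or protodeboronation, and intermolecular coupling may compete with ring closure. The fallback reverses the polarity of C5 through an organozinc instead of a borane and sets out from tetronic acid 15. Hydroboration of the vinyl group with 9-BBN and oxidation with NaBO3·4H2O would give 4-hydroxy-3-[(3R,4S,7E)-4-(dimethoxymethyl)-1-hydroxy-8,12-dimethyltrideca-7,11-dien-3-yl]furan-2(5H)-one F1. Double sulfonylation (TsCl, Et3N, DMAP, CH2Cl2) would give the bis-tosylate F2. NaI in acetone would exchange only the alkyl tosylate to give the iodo enol tosylate F3. Zinc insertion into the C5–I bond (Zn dust, LiCl, THF) followed by intramolecular Negishi coupling (Pd(OAc)2, SPhos, high dilution) would close the same C1–C5 bond and return to butenolide 19.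

Step 10. Aminolysis of the hindered tetrasubstituted lactone may stall, or the Z-hydroxy amide may relactonise before it is acetylated; the hindered amide may also be slow in step 11. The fallback avoids the amide and sets out from butenolide 19. Reduction with i-Bu2AlH (3 equiv, CH2Cl2, −78 → 0 °C) would give [(3R)-3-[(2S,5E)-1,1-dimethoxy-6,10-dimethylundeca-5,9-dien-2-yl]cyclopent-1-ene-1,2-diyl]dimethanol F4. Selective acylation of the less hindered hydroxymethyl group on C1 (lipase from Burkholderia cepacia, vinyl acetate, or AcCl, 2,4,6-collidine, −78 °C) would give the hydroxy acetate F5. Oxidation of the remaining allylic alcohol with MnO2 (CH2Cl2, rt) would return to enal acetal 22; the regioselectivity of the mono-acylation is the weak point of this detour.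

Step 7. The ester enolate may be O-acylated or quenched by ketene formation from the acid chloride, and the β-keto ester may undergo retro-Claisen cleavage during methanolysis. The fallback builds the tetronic acid by Dieckmann cyclisation and sets out from ester 12. Saponification (LiOH, THF/H2O) would give (3R,4S,7E)-4-(dimethoxymethyl)-3-ethenyl-8,12-dimethyltrideca-7,11-dienoic acid F6. O-Alkylation of the carboxylate with methyl bromoacetate (K2CO3, DMF) would give the glycolate diester F7. Dieckmann cyclisation (KOt-Bu, THF, 0 °C → rt) would return to tetronic acid 15.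

Further compounds
F1 | step 9 | 4-hydroxy-3-[(3R,4S,7E)-4-(dimethoxymethyl)-1-hydroxy-8,12-dimethyltrideca-7,11-dien-3-yl]furan-2(5H)-one | O=C1OCC(O)=C1[C@@H]([C@@H](C(OC)OC)CC/C=C(\C)CCC=C(C)C)CCO
F2 | step 9 | (3R,4S,7E)-4-(dimethoxymethyl)-8,12-dimethyl-3-[2-oxo-4-(tosyloxy)-2,5-dihydrofuran-3-yl]trideca-7,11-dien-1-yl 4-methylbenzenesulfonate | O=C1OCC(OS(=O)(=O)c2ccc(C)cc2)=C1[C@@H]([C@@H](C(OC)OC)CC/C=C(\C)CCC=C(C)C)CCOS(=O)(=O)c1ccc(C)cc1
F3 | step 9 | 4-[(3R,4S,7E)-4-(dimethoxymethyl)-1-iodo-8,12-dimethyltrideca-7,11-dien-3-yl]-5-oxo-2,5-dihydrofuran-3-yl 4-methylbenzenesulfonate | O=C1OCC(OS(=O)(=O)c2ccc(C)cc2)=C1[C@@H]([C@@H](C(OC)OC)CC/C=C(\C)CCC=C(C)C)CCI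
F4 | step 10 | [(3R)-3-[(2S,5E)-1,1-dimethoxy-6,10-dimethylundeca-5,9-dien-2-yl]cyclopent-1-ene-1,2-diyl]dimethanol | OCC1=C(CO)[C@@H]([C@@H](C(OC)OC)CC/C=C(\C)CCC=C(C)C)CC1
F5 | step 10 | [(3R)-3-[(2S,5E)-1,1-dimethoxy-6,10-dimethylundeca-5,9-dien-2-yl]-2-(hydroxymethyl)cyclopent-1-en-1-yl]methyl acetate | CC(=O)OCC1=C(CO)[C@@H]([C@@H](C(OC)OC)CC/C=C(\C)CCC=C(C)C)CC1
F6 | step 7 | (3R,4S,7E)-4-(dimethoxymethyl)-3-ethenyl-8,12-dimethyltrideca-7,11-dienoic acid | OC(=O)C[C@@H]([C@@H](C(OC)OC)CC/C=C(\C)CCC=C(C)C)C=C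
F7 | step 7 | 2-methoxy-2-oxoethyl (3R,4S,7E)-4-(dimethoxymethyl)-3-ethenyl-8,12-dimethyltrideca-7,11-dienoate | COC(=O)COC(=O)C[C@@H]([C@@H](C(OC)OC)CC/C=C(\C)CCC=C(C)C)C=C
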